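**Plan**

- Retrosynthesis: the twenty O–CH3 bonds are cut last. The ether bonds to C1 of rings B, D, F and H are cut as SNAr reactions of 4-fluoro-2,6-dimethoxybenzaldehyde, whose formyl group is the masked C4 oxygen (Baeyer–Villiger).
- Rings C, E and G are each cut at C5–C6 (six-electron closure of a dienylketene) and at C1–C2 (addition of an α-lithiated aryl vinyl ether to dimethyl squarate).
- Enabling feature: ring C (and likewise E and G) carries oxygen on C1 to C5 and hydrogen only on C6, with aryl ether oxygens on adjacent C1 and C2. C2–C5 are therefore the four squarate carbons and C1–C6 an aryloxyvinyl unit.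
- Forward: ring A is bought and ring B is added by SNAr and Baeyer–Villiger. A six-step cycle (vinylation, squarate addition with O-silylation, ring expansion, methylation, fluoride-triggered SNAr, Baeyer–Villiger) is then run three times for rings C/D, E/F and G/H, and BBr3 ends the route.
- Stereochemistry: the target is achiral. The racemic carbinol centres of the cyclobutenones vanish on ring expansion, and the vinyl group is placed inward on the ketene by outward rotation of the silyloxy group.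

Key step: step 5

**Conventions and assumption**

- Rings are lettered A to H from the 2,4,6-trioxygenated end; each ring is numbered from the carbon bearing the ether oxygen to the preceding ring (ring A from the carbon bearing the oxygen to ring B).
- ArAB = 2,6-dimethoxy-4-(2,4,6-trimethoxyphenoxy)phenyl.
- ArAD = 4-[2,3,4-trimethoxy-6-(ArAB-oxy)phenoxy]-2,6-dimethoxyphenyl.
- ArAF = 4-[2,3,4-trimethoxy-6-(ArAD-oxy)phenoxy]-2,6-dimethoxyphenyl.
- ArAH = 4-[2,3,4-trimethoxy-6-(ArAF-oxy)phenoxy]-2,6-dimethoxyphenyl.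
- TBS = tert-butyldimethylsilyl.
- Assumption: the tertiary alkoxide of each squarate adduct is capped as its TBS ether, so ring expansion delivers the two para oxygens of rings C, E and G already differentiated (C2–OTBS, C5–OH). Free phenols are handled under argon.

**Route**

Step 1
Reactants: 1 2,4,6-trimethoxyphenol; 2 4-fluoro-2,6-dimethoxybenzaldehyde
Product: 3 ArAB–CHO (2,6-dimethoxy-4-(2,4,6-trimethoxyphenoxy)benzaldehyde)
Conditions: K2CO3, DMF, 110 °C, argon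
Reagents that add atoms: none
Why: Nucleophilic aromatic substitution (SNAr), in which the fluoride of 2 is para to the formyl group that stabilises the Meisenheimer adduct and sits on a carbon flanked only by hydrogens, so the doubly ortho-substituted phenoxide of 1 should add without steric penalty.

Step 2
Reactants: 3 ArAB–CHO
Product: 5 ArAB–OH (2,6-dimethoxy-4-(2,4,6-trimethoxyphenoxy)phenol), via aryl formate 4 (not isolated)
Conditions: mCPBA, CH2Cl2, 0 °C to rt; then K2CO3 (cat.), MeOH, rt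
Reagents that add atoms: mCPBA (3-chloroperoxybenzoic acid), OOC(=O)c1cccc(Cl)c1
Why: Baeyer–Villiger (Dakin-type) oxidation in which the electron-rich trioxygenated aryl group migrates in preference to hydrogen, followed by methanolysis of the aryl formate.

Step 3
Reactants: 5 ArAB–OH
Product: 6 ArAB–OCH=CH2 (2-(ethenyloxy)-1,3-dimethoxy-5-(2,4,6-trimethoxyphenoxy)benzene)
Conditions: vinyl acetate, [Ir(cod)Cl]2 (cat.), Na2CO3, toluene, 100 °C
Reagents that add atoms: vinyl acetate, C=COC(C)=O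
Why: Iridium-catalysed transfer vinylation of a phenol (aryloxide addition to coordinated vinyl acetate, then loss of acetate), chosen because its non-oxidising conditions suit an electron-rich hydroquinone monoether.

Step 4
Reactants: 6 ArAB–OCH=CH2; 7 dimethyl squarate
Product: 10 racemic 4-[(tert-butyldimethylsilyl)oxy]-2,3-dimethoxy-4-[1-(ArAB-oxy)ethenyl]cyclobut-2-en-1-one, via lithiated enol ether 8 (not isolated), via lithium alkoxide 9 (not isolated)
Conditions: t-BuLi (1.05 equiv), THF, −78 °C; cannulated into 7, THF, −78 °C; then TBSOTf, −78 to 0 °C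
Reagents that add atoms: TBSOTf (tert-butyldimethylsilyl trifluoromethanesulfonate), CC(C)(C)[Si](C)(C)OS(=O)(=O)C(F)(F)F
Why: Kinetic α-lithiation of the enol ether by t-BuLi (the vinylic hydrogen geminal to the aryloxy oxygen is the most acidic site, as in the ready 2-lithiation of benzofuran and 1,4-benzodioxin, and both positions ortho to the vinyloxy group are blocked by methoxy groups), 1,2-addition of the vinyllithium to one squarate carbonyl and O-silylation of the tertiary alkoxide should give 10; the carbinol stereocentre forms without control as a racemate and is erased in step 5.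

Step 5
Reactants: 10 racemic 4-[(tert-butyldimethylsilyl)oxy]-2,3-dimethoxy-4-[1-(ArAB-oxy)ethenyl]cyclobut-2-en-1-one
Product: 13 4-[(tert-butyldimethylsilyl)oxy]-2,3-dimethoxy-5-(ArAB-oxy)phenol (rings A–B–C with C2–OTBS and C5–OH), via (Z)-dienylketene 11 (not isolated), via cyclohexa-2,4-dienone 12 (not isolated)
Conditions: degassed p-xylene, 138 °C, argon
Reagents that add atoms: none
Why: Heating cleaves the C(=O)–C(OSi) bond of the four-membered ring in a conrotatory four-electron electrocyclic opening in which the silyloxy donor on the sp3 carbon turns outward, so the aryloxyvinyl group ends up inward on (Z)-dienylketene 11. A disrotatory six-electron electrocyclisation then bonds the ketene carbon to the vinyl CH2 terminus, which creates the C5–C6 bond and closes ring C as the six-membered carbocycle of dienone 12, and enolisation aromatises 12 to phenol 13. The closest known reaction type is the Moore rearrangement of 4-alkenyl-4-hydroxy- and 4-silyloxycyclobutenones made from squarate esters, α-alkoxyvinyl examples included. No stereocentre is formed and the racemic carbinol centre of 10 is erased. The selectivity required is the direction of rotation in the ring opening, and the strong outward preference of an oxygen donor on the breaking bond secures it. Keeping that oxygen silylated also shuts off lactonisation of the ketene to a butenolide and hands on the two para oxygens of ring C differentiated as C2–OTBS and C5–OH.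

Step 6
Reactants: 13 4-[(tert-butyldimethylsilyl)oxy]-2,3-dimethoxy-5-(ArAB-oxy)phenol
Product: 14 tert-butyl[2,3,4-trimethoxy-6-(ArAB-oxy)phenoxy]dimethylsilane
Conditions: MeOH, PPh3, DIAD, THF, 0 °C to rt
Reagents that add atoms: methanol, CO
Why: Mitsunobu etherification of the only free phenol (C5–OH) under neutral conditions, which leaves the aryl silyl ether at C2 untouched.

Step 7
Reactants: 14 tert-butyl[2,3,4-trimethoxy-6-(ArAB-oxy)phenoxy]dimethylsilane; 2 4-fluoro-2,6-dimethoxybenzaldehyde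
Product: 15 ArAD–CHO (4-[2,3,4-trimethoxy-6-(ArAB-oxy)phenoxy]-2,6-dimethoxybenzaldehyde)
Conditions: CsF, DMF, 90 °C
Reagents that add atoms: none
Why: Fluoride-triggered desilylation releases the ring C C2 phenoxide in the flask, which displaces the para-formyl-activated fluoride of 2 by SNAr at an unhindered carbon, the fluoride set free carrying the desilylation forward.

Step 8
Reactants: 15 ArAD–CHO
Product: 17 ArAD–OH, via aryl formate 16 (not isolated)
Conditions: mCPBA, CH2Cl2, 0 °C to rt; then K2CO3 (cat.), MeOH, rt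
Reagents that add atoms: mCPBA (3-chloroperoxybenzoic acid), OOC(=O)c1cccc(Cl)c1
Why: Baeyer–Villiger (Dakin-type) oxidation with migration of the electron-rich ring D aryl group, then methanolysis of the formate to the ring D C4 phenol.

Step 9
Reactants: 17 ArAD–OH
Product: 18 ArAD–OCH=CH2
Conditions: vinyl acetate, [Ir(cod)Cl]2 (cat.), Na2CO3, toluene, 100 °C
Reagents that add atoms: vinyl acetate, C=COC(C)=O
Why: Iridium-catalysed transfer vinylation of the phenol, as in step 3.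

Step 10
Reactants: 18 ArAD–OCH=CH2; 7 dimethyl squarate
Product: 21 racemic 4-[(tert-butyldimethylsilyl)oxy]-2,3-dimethoxy-4-[1-(ArAD-oxy)ethenyl]cyclobut-2-en-1-one, via lithiated enol ether 19 (not isolated), via lithium alkoxide 20 (not isolated)
Conditions: t-BuLi (1.05 equiv), THF, −78 °C; cannulated into 7, THF, −78 °C; then TBSOTf, −78 to 0 °C
Reagents that add atoms: TBSOTf (tert-butyldimethylsilyl trifluoromethanesulfonate), CC(C)(C)[Si](C)(C)OS(=O)(=O)C(F)(F)F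
Why: The same α-lithiation of the enol ether, 1,2-addition to the squarate ester and alkoxide silylation as in step 4; the racemic carbinol centre is erased in step 11.

Step 11
Reactants: 21 racemic 4-[(tert-butyldimethylsilyl)oxy]-2,3-dimethoxy-4-[1-(ArAD-oxy)ethenyl]cyclobut-2-en-1-one
Product: 24 4-[(tert-butyldimethylsilyl)oxy]-2,3-dimethoxy-5-(ArAD-oxy)phenol (rings A–E), via (Z)-dienylketene 22 (not isolated), via cyclohexa-2,4-dienone 23 (not isolated)
Conditions: degassed p-xylene, 138 °C, argon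
Reagents that add atoms: none
Why: Moore rearrangement as in step 5 (conrotatory opening with the silyloxy group outward, six-electron closure of the ketene onto the vinyl terminus, enolisation), which builds ring E.

Step 12
Reactants: 24 4-[(tert-butyldimethylsilyl)oxy]-2,3-dimethoxy-5-(ArAD-oxy)phenol
Product: 25 tert-butyl[2,3,4-trimethoxy-6-(ArAD-oxy)phenoxy]dimethylsilane
Conditions: MeOH, PPh3, DIAD, THF, 0 °C to rt
Reagents that add atoms: methanol, CO
Why: Mitsunobu etherification of the single free phenol (ring E C5–OH) under neutral conditions that spare the silyl ether.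

Step 13
Reactants: 25 tert-butyl[2,3,4-trimethoxy-6-(ArAD-oxy)phenoxy]dimethylsilane; 2 4-fluoro-2,6-dimethoxybenzaldehyde
Product: 26 ArAF–CHO (4-[2,3,4-trimethoxy-6-(ArAD-oxy)phenoxy]-2,6-dimethoxybenzaldehyde)
Conditions: CsF, DMF, 90 °C
Reagents that add atoms: none
Why: Fluoride-triggered desilylation and SNAr of the ring E C2 phenoxide on the para-formyl-activated fluoride, as in step 7.

Step 14
Reactants: 26 ArAF–CHO
Product: 28 ArAF–OH, via aryl formate 27 (not isolated)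
Conditions: mCPBA, CH2Cl2, 0 °C to rt; then K2CO3 (cat.), MeOH, rt
Reagents that add atoms: mCPBA (3-chloroperoxybenzoic acid), OOC(=O)c1cccc(Cl)c1
Why: Baeyer–Villiger (Dakin-type) oxidation with aryl migration and methanolysis of the formate, as in step 2.

Step 15
Reactants: 28 ArAF–OH
Product: 29 ArAF–OCH=CH2
Conditions: vinyl acetate, [Ir(cod)Cl]2 (cat.), Na2CO3, toluene, 100 °C
Reagents that add atoms: vinyl acetate, C=COC(C)=O
Why: Iridium-catalysed transfer vinylation of the phenol, as in step 3.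

Step 16
Reactants: 29 ArAF–OCH=CH2; 7 dimethyl squarate
Product: 32 racemic 4-[(tert-butyldimethylsilyl)oxy]-2,3-dimethoxy-4-[1-(ArAF-oxy)ethenyl]cyclobut-2-en-1-one, via lithiated enol ether 30 (not isolated), via lithium alkoxide 31 (not isolated)
Conditions: t-BuLi (1.05 equiv), THF, −78 °C; cannulated into 7, THF, −78 °C; then TBSOTf, −78 to 0 °C
Reagents that add atoms: TBSOTf (tert-butyldimethylsilyl trifluoromethanesulfonate), CC(C)(C)[Si](C)(C)OS(=O)(=O)C(F)(F)F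
Why: The same α-lithiation of the enol ether, 1,2-addition to the squarate ester and alkoxide silylation as in step 4; the racemic carbinol centre is erased in step 17.

Step 17
Reactants: 32 racemic 4-[(tert-butyldimethylsilyl)oxy]-2,3-dimethoxy-4-[1-(ArAF-oxy)ethenyl]cyclobut-2-en-1-one
Product: 35 4-[(tert-butyldimethylsilyl)oxy]-2,3-dimethoxy-5-(ArAF-oxy)phenol (rings A–G), via (Z)-dienylketene 33 (not isolated), via cyclohexa-2,4-dienone 34 (not isolated)
Conditions: degassed p-xylene, 138 °C, argon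
Reagents that add atoms: none
Why: Moore rearrangement as in step 5, which builds ring G by six-electron closure of the dienylketene and enolisation.

Step 18
Reactants: 35 4-[(tert-butyldimethylsilyl)oxy]-2,3-dimethoxy-5-(ArAF-oxy)phenol
Product: 36 tert-butyl[2,3,4-trimethoxy-6-(ArAF-oxy)phenoxy]dimethylsilane
Conditions: MeOH, PPh3, DIAD, THF, 0 °C to rt
Reagents that add atoms: methanol, CO
Why: Mitsunobu etherification of the single free phenol (ring G C5–OH) under neutral conditions that spare the silyl ether.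

Step 19
Reactants: 36 tert-butyl[2,3,4-trimethoxy-6-(ArAF-oxy)phenoxy]dimethylsilane; 2 4-fluoro-2,6-dimethoxybenzaldehyde
Product: 37 ArAH–CHO (4-[2,3,4-trimethoxy-6-(ArAF-oxy)phenoxy]-2,6-dimethoxybenzaldehyde)
Conditions: CsF, DMF, 90 °C
Reagents that add atoms: none
Why: Fluoride-triggered desilylation and SNAr of the ring G C2 phenoxide on the para-formyl-activated fluoride, as in step 7, which attaches ring H.

Step 20
Reactants: 37 ArAH–CHO
Product: 39 ArAH–OH (permethylated octamer with one free phenol at ring H C4), via aryl formate 38 (not isolated)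
Conditions: mCPBA, CH2Cl2, 0 °C to rt; then K2CO3 (cat.), MeOH, rt
Reagents that add atoms: mCPBA (3-chloroperoxybenzoic acid), OOC(=O)c1cccc(Cl)c1
Why: Baeyer–Villiger (Dakin-type) oxidation with aryl migration and methanolysis of the formate, which installs the third oxygen of ring H.

Step 21
Reactants: 39 ArAH–OH
Product: 40 CNP0206369.0 (39 with all twenty O-methyl groups replaced by hydrogen; twenty-one free hydroxyls)
Conditions: BBr3 (large excess), CH2Cl2, −78 °C to rt, argon; then H2O, 0 °C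
Reagents that add atoms: none
Why: Lewis acid ether cleavage in which BBr3 coordinates each methoxy oxygen and bromide removes the methyl group by SN2, while the seven diaryl ether bonds, which offer no sp3 carbon, should remain intact.

**Compound list**

1 | 2,4,6-trimethoxyphenol (ring A) | COc1cc(OC)c(O)c(OC)c1 | starting material
2 | 4-fluoro-2,6-dimethoxybenzaldehyde | COc1cc(F)cc(OC)c1C=O | starting material
3 | ArAB–CHO, 2,6-dimethoxy-4-(2,4,6-trimethoxyphenoxy)benzaldehyde | COc1cc(OC)c(Oc2cc(OC)c(C=O)c(OC)c2)c(OC)c1 | intermediate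
4 | ArAB–OCHO, 2,6-dimethoxy-4-(2,4,6-trimethoxyphenoxy)phenyl formate | COc1cc(OC)c(Oc2cc(OC)c(OC=O)c(OC)c2)c(OC)c1 | intermediate
5 | ArAB–OH, 2,6-dimethoxy-4-(2,4,6-trimethoxyphenoxy)phenol | COc1cc(OC)c(Oc2cc(OC)c(O)c(OC)c2)c(OC)c1 | intermediate
6 | ArAB–OCH=CH2, 2-(ethenyloxy)-1,3-dimethoxy-5-(2,4,6-trimethoxyphenoxy)benzene | COc1cc(OC)c(Oc2cc(OC)c(OC=C)c(OC)c2)c(OC)c1 | intermediate
7 | dimethyl squarate (3,4-dimethoxycyclobut-3-ene-1,2-dione) | COC1=C(OC)C(=O)C1=O | starting material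
8 | [1-(ArAB-oxy)ethenyl]lithium | COc1cc(OC)c(Oc2cc(OC)c(OC([Li])=C)c(OC)c2)c(OC)c1 | intermediate
9 | lithium alkoxide of racemic 4-hydroxy-2,3-dimethoxy-4-[1-(ArAB-oxy)ethenyl]cyclobut-2-en-1-one | COc1cc(OC)c(Oc2cc(OC)c(OC(=C)C3([O-])C(OC)=C(OC)C3=O)c(OC)c2)c(OC)c1.[Li+] | intermediate
10 | racemic 4-[(tert-butyldimethylsilyl)oxy]-2,3-dimethoxy-4-[1-(ArAB-oxy)ethenyl]cyclobut-2-en-1-one | COc1cc(OC)c(Oc2cc(OC)c(OC(=C)C3(O[Si](C)(C)C(C)(C)C)C(OC)=C(OC)C3=O)c(OC)c2)c(OC)c1 | intermediate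
11 | (3Z)-4-[(tert-butyldimethylsilyl)oxy]-2,3-dimethoxy-5-(ArAB-oxy)hexa-1,3,5-trien-1-one | COc1cc(OC)c(Oc2cc(OC)c(OC(=C)/C(O[Si](C)(C)C(C)(C)C)=C(OC)\C(OC)=C=O)c(OC)c2)c(OC)c1 | intermediate
12 | 4-[(tert-butyldimethylsilyl)oxy]-2,3-dimethoxy-5-(ArAB-oxy)cyclohexa-2,4-dien-1-one | COc1cc(OC)c(Oc2cc(OC)c(OC3=C(O[Si](C)(C)C(C)(C)C)C(OC)=C(OC)C(=O)C3)c(OC)c2)c(OC)c1 | intermediate
13 | 4-[(tert-butyldimethylsilyl)oxy]-2,3-dimethoxy-5-(ArAB-oxy)phenol | COc1cc(OC)c(Oc2cc(OC)c(Oc3cc(O)c(OC)c(OC)c3O[Si](C)(C)C(C)(C)C)c(OC)c2)c(OC)c1 | intermediate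
14 | tert-butyl[2,3,4-trimethoxy-6-(ArAB-oxy)phenoxy]dimethylsilane | COc1cc(OC)c(Oc2cc(OC)c(Oc3cc(OC)c(OC)c(OC)c3O[Si](C)(C)C(C)(C)C)c(OC)c2)c(OC)c1 | intermediate
15 | ArAD–CHO | COc1cc(OC)c(Oc2cc(OC)c(Oc3cc(OC)c(OC)c(OC)c3Oc3cc(OC)c(C=O)c(OC)c3)c(OC)c2)c(OC)c1 | intermediate
16 | ArAD–OCHO (aryl formate) | COc1cc(OC)c(Oc2cc(OC)c(Oc3cc(OC)c(OC)c(OC)c3Oc3cc(OC)c(OC=O)c(OC)c3)c(OC)c2)c(OC)c1 | intermediate
17 | ArAD–OH | COc1cc(OC)c(Oc2cc(OC)c(Oc3cc(OC)c(OC)c(OC)c3Oc3cc(OC)c(O)c(OC)c3)c(OC)c2)c(OC)c1 | intermediate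
18 | ArAD–OCH=CH2 | COc1cc(OC)c(Oc2cc(OC)c(Oc3cc(OC)c(OC)c(OC)c3Oc3cc(OC)c(OC=C)c(OC)c3)c(OC)c2)c(OC)c1 | intermediate
19 | [1-(ArAD-oxy)ethenyl]lithium | COc1cc(OC)c(Oc2cc(OC)c(Oc3cc(OC)c(OC)c(OC)c3Oc3cc(OC)c(OC([Li])=C)c(OC)c3)c(OC)c2)c(OC)c1 | intermediate
20 | lithium alkoxide of racemic 4-hydroxy-2,3-dimethoxy-4-[1-(ArAD-oxy)ethenyl]cyclobut-2-en-1-one | COc1cc(OC)c(Oc2cc(OC)c(Oc3cc(OC)c(OC)c(OC)c3Oc3cc(OC)c(OC(=C)C4([O-])C(OC)=C(OC)C4=O)c(OC)c3)c(OC)c2)c(OC)c1.[Li+] | intermediate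
21 | racemic 4-[(tert-butyldimethylsilyl)oxy]-2,3-dimethoxy-4-[1-(ArAD-oxy)ethenyl]cyclobut-2-en-1-one | COc1cc(OC)c(Oc2cc(OC)c(Oc3cc(OC)c(OC)c(OC)c3Oc3cc(OC)c(OC(=C)C4(O[Si](C)(C)C(C)(C)C)C(OC)=C(OC)C4=O)c(OC)c3)c(OC)c2)c(OC)c1 | intermediate
22 | (3Z)-4-[(tert-butyldimethylsilyl)oxy]-2,3-dimethoxy-5-(ArAD-oxy)hexa-1,3,5-trien-1-one | COc1cc(OC)c(Oc2cc(OC)c(Oc3cc(OC)c(OC)c(OC)c3Oc3cc(OC)c(OC(=C)/C(O[Si](C)(C)C(C)(C)C)=C(OC)\C(OC)=C=O)c(OC)c3)c(OC)c2)c(OC)c1 | intermediate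
23 | 4-[(tert-butyldimethylsilyl)oxy]-2,3-dimethoxy-5-(ArAD-oxy)cyclohexa-2,4-dien-1-one | COc1cc(OC)c(Oc2cc(OC)c(Oc3cc(OC)c(OC)c(OC)c3Oc3cc(OC)c(OC4=C(O[Si](C)(C)C(C)(C)C)C(OC)=C(OC)C(=O)C4)c(OC)c3)c(OC)c2)c(OC)c1 | intermediate
24 | 4-[(tert-butyldimethylsilyl)oxy]-2,3-dimethoxy-5-(ArAD-oxy)phenol | COc1cc(OC)c(Oc2cc(OC)c(Oc3cc(OC)c(OC)c(OC)c3Oc3cc(OC)c(Oc4cc(O)c(OC)c(OC)c4O[Si](C)(C)C(C)(C)C)c(OC)c3)c(OC)c2)c(OC)c1 | intermediate
25 | tert-butyl[2,3,4-trimethoxy-6-(ArAD-oxy)phenoxy]dimethylsilane | COc1cc(OC)c(Oc2cc(OC)c(Oc3cc(OC)c(OC)c(OC)c3Oc3cc(OC)c(Oc4cc(OC)c(OC)c(OC)c4O[Si](C)(C)C(C)(C)C)c(OC)c3)c(OC)c2)c(OC)c1 | intermediate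
26 | ArAF–CHO | COc1cc(OC)c(Oc2cc(OC)c(Oc3cc(OC)c(OC)c(OC)c3Oc3cc(OC)c(Oc4cc(OC)c(OC)c(OC)c4Oc4cc(OC)c(C=O)c(OC)c4)c(OC)c3)c(OC)c2)c(OC)c1 | intermediate
27 | ArAF–OCHO (aryl formate) | COc1cc(OC)c(Oc2cc(OC)c(Oc3cc(OC)c(OC)c(OC)c3Oc3cc(OC)c(Oc4cc(OC)c(OC)c(OC)c4Oc4cc(OC)c(OC=O)c(OC)c4)c(OC)c3)c(OC)c2)c(OC)c1 | intermediate
28 | ArAF–OH | COc1cc(OC)c(Oc2cc(OC)c(Oc3cc(OC)c(OC)c(OC)c3Oc3cc(OC)c(Oc4cc(OC)c(OC)c(OC)c4Oc4cc(OC)c(O)c(OC)c4)c(OC)c3)c(OC)c2)c(OC)c1 | intermediate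
29 | ArAF–OCH=CH2 | COc1cc(OC)c(Oc2cc(OC)c(Oc3cc(OC)c(OC)c(OC)c3Oc3cc(OC)c(Oc4cc(OC)c(OC)c(OC)c4Oc4cc(OC)c(OC=C)c(OC)c4)c(OC)c3)c(OC)c2)c(OC)c1 | intermediate
30 | [1-(ArAF-oxy)ethenyl]lithium | COc1cc(OC)c(Oc2cc(OC)c(Oc3cc(OC)c(OC)c(OC)c3Oc3cc(OC)c(Oc4cc(OC)c(OC)c(OC)c4Oc4cc(OC)c(OC([Li])=C)c(OC)c4)c(OC)c3)c(OC)c2)c(OC)c1 | intermediate
31 | lithium alkoxide of racemic 4-hydroxy-2,3-dimethoxy-4-[1-(ArAF-oxy)ethenyl]cyclobut-2-en-1-one | COc1cc(OC)c(Oc2cc(OC)c(Oc3cc(OC)c(OC)c(OC)c3Oc3cc(OC)c(Oc4cc(OC)c(OC)c(OC)c4Oc4cc(OC)c(OC(=C)C5([O-])C(OC)=C(OC)C5=O)c(OC)c4)c(OC)c3)c(OC)c2)c(OC)c1.[Li+] | intermediate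
32 | racemic 4-[(tert-butyldimethylsilyl)oxy]-2,3-dimethoxy-4-[1-(ArAF-oxy)ethenyl]cyclobut-2-en-1-one | COc1cc(OC)c(Oc2cc(OC)c(Oc3cc(OC)c(OC)c(OC)c3Oc3cc(OC)c(Oc4cc(OC)c(OC)c(OC)c4Oc4cc(OC)c(OC(=C)C5(O[Si](C)(C)C(C)(C)C)C(OC)=C(OC)C5=O)c(OC)c4)c(OC)c3)c(OC)c2)c(OC)c1 | intermediate
33 | (3Z)-4-[(tert-butyldimethylsilyl)oxy]-2,3-dimethoxy-5-(ArAF-oxy)hexa-1,3,5-trien-1-one | COc1cc(OC)c(Oc2cc(OC)c(Oc3cc(OC)c(OC)c(OC)c3Oc3cc(OC)c(Oc4cc(OC)c(OC)c(OC)c4Oc4cc(OC)c(OC(=C)/C(O[Si](C)(C)C(C)(C)C)=C(OC)\C(OC)=C=O)c(OC)c4)c(OC)c3)c(OC)c2)c(OC)c1 | intermediate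
34 | 4-[(tert-butyldimethylsilyl)oxy]-2,3-dimethoxy-5-(ArAF-oxy)cyclohexa-2,4-dien-1-one | COc1cc(OC)c(Oc2cc(OC)c(Oc3cc(OC)c(OC)c(OC)c3Oc3cc(OC)c(Oc4cc(OC)c(OC)c(OC)c4Oc4cc(OC)c(OC5=C(O[Si](C)(C)C(C)(C)C)C(OC)=C(OC)C(=O)C5)c(OC)c4)c(OC)c3)c(OC)c2)c(OC)c1 | intermediate
35 | 4-[(tert-butyldimethylsilyl)oxy]-2,3-dimethoxy-5-(ArAF-oxy)phenol | COc1cc(OC)c(Oc2cc(OC)c(Oc3cc(OC)c(OC)c(OC)c3Oc3cc(OC)c(Oc4cc(OC)c(OC)c(OC)c4Oc4cc(OC)c(Oc5cc(O)c(OC)c(OC)c5O[Si](C)(C)C(C)(C)C)c(OC)c4)c(OC)c3)c(OC)c2)c(OC)c1 | intermediate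
36 | tert-butyl[2,3,4-trimethoxy-6-(ArAF-oxy)phenoxy]dimethylsilane | COc1cc(OC)c(Oc2cc(OC)c(Oc3cc(OC)c(OC)c(OC)c3Oc3cc(OC)c(Oc4cc(OC)c(OC)c(OC)c4Oc4cc(OC)c(Oc5cc(OC)c(OC)c(OC)c5O[Si](C)(C)C(C)(C)C)c(OC)c4)c(OC)c3)c(OC)c2)c(OC)c1 | intermediate
37 | ArAH–CHO | COc1cc(OC)c(Oc2cc(OC)c(Oc3cc(OC)c(OC)c(OC)c3Oc3cc(OC)c(Oc4cc(OC)c(OC)c(OC)c4Oc4cc(OC)c(Oc5cc(OC)c(OC)c(OC)c5Oc5cc(OC)c(C=O)c(OC)c5)c(OC)c4)c(OC)c3)c(OC)c2)c(OC)c1 | intermediate
38 | ArAH–OCHO (aryl formate) | COc1cc(OC)c(Oc2cc(OC)c(Oc3cc(OC)c(OC)c(OC)c3Oc3cc(OC)c(Oc4cc(OC)c(OC)c(OC)c4Oc4cc(OC)c(Oc5cc(OC)c(OC)c(OC)c5Oc5cc(OC)c(OC=O)c(OC)c5)c(OC)c4)c(OC)c3)c(OC)c2)c(OC)c1 | intermediate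
39 | ArAH–OH | COc1cc(OC)c(Oc2cc(OC)c(Oc3cc(OC)c(OC)c(OC)c3Oc3cc(OC)c(Oc4cc(OC)c(OC)c(OC)c4Oc4cc(OC)c(Oc5cc(OC)c(OC)c(OC)c5Oc5cc(OC)c(O)c(OC)c5)c(OC)c4)c(OC)c3)c(OC)c2)c(OC)c1 | intermediate
40 | CNP0206369.0 | Oc1cc(O)c(Oc2cc(O)c(Oc3cc(O)c(O)c(O)c3Oc3cc(O)c(Oc4cc(O)c(O)c(O)c4Oc4cc(O)c(Oc5cc(O)c(O)c(O)c5Oc5cc(O)c(O)c(O)c5)c(O)c4)c(O)c3)c(O)c2)c(O)c1 | target

**Step count**

Total: 21 steps. Longest linear sequence: 21 steps (1 to 40).

**Steps most likely to fail**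

1. Step 4 (the same operation recurs in steps 10 and 16). Deprotonation by t-BuLi may stray to ring positions flanked by two oxygens, or the lithiated aryloxyethene may lose aryloxide before it meets the squarate. The fallback makes the same organolithium by tin–lithium exchange instead of deprotonation. It sets out from phenol 5 and returns at 10.
   - Trichloroethylene, K2CO3 and DMF at 70 °C should give the (E)-1,2-dichloroethenyl aryl ether F1.
   - n-BuLi (2.2 equiv, THF, −78 °C) followed by a methanol quench should convert it, by elimination and chlorine–lithium exchange, into the aryl ethynyl ether F2.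
   - Hydrostannation with Bu3SnH and Pd(PPh3)4 (cat.) should place tin on the oxygen-bearing carbon and give the 1-aryloxyvinylstannane F3.
   - n-BuLi at −78 °C then exchanges tin for lithium to give 8 regiospecifically; addition to 7 and silylation with TBSOTf proceed as in the route.

2. Step 7 (recurring in steps 13 and 19). Substitution by the doubly ortho-substituted phenoxide may be slow enough that the fluoroaldehyde is consumed in side reactions at the formyl group. The fallback forms the same ether bond by copper catalysis. It sets out from 14 and returns at phenol 17, bypassing 15 and step 8.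
   - TBAF in THF at 0 °C should free the ring C phenol, 2,3,4-trimethoxy-6-(ArAB-oxy)phenol F4.
   - Benzylation of commercial 4-bromo-2,6-dimethoxyphenol (BnBr, K2CO3, acetone) gives 2-(benzyloxy)-5-bromo-1,3-dimethoxybenzene F5.
   - Ullmann-type coupling of F4 with F5 (CuI, picolinic acid, K3PO4, DMSO, 90 °C) should give the ring D benzyl ether F6.
   - Hydrogenolysis (H2, Pd/C, EtOAc) then delivers 17.

3. Step 21. Cleavage of twenty methyl ethers may stop short, and the pyrogallol-type rings may oxidise in air while partly demethylated material is being separated. The fallback isolates the product as a stable ester and releases it under acid. It sets out from 39 and returns at 40.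
   - After the BBr3 treatment and an argon-blanketed aqueous quench, the crude polyphenol is acetylated (Ac2O, pyridine, DMAP) to the henicosaacetate F7.
   - F7 can be chromatographed on silica, and incompletely demethylated material can be separated and resubmitted.
   - Acid-catalysed transesterification (HCl generated from AcCl in degassed MeOH, rt) then releases 40.

**Further compounds**

F1 | step 4 | 2-{[(E)-1,2-dichloroethenyl]oxy}-1,3-dimethoxy-5-(2,4,6-trimethoxyphenoxy)benzene | COc1cc(OC)c(Oc2cc(OC)c(O/C(Cl)=C\Cl)c(OC)c2)c(OC)c1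
F2 | step 4 | 2-(ethynyloxy)-1,3-dimethoxy-5-(2,4,6-trimethoxyphenoxy)benzene | COc1cc(OC)c(Oc2cc(OC)c(OC#C)c(OC)c2)c(OC)c1
F3 | step 4 | tributyl{1-[2,6-dimethoxy-4-(2,4,6-trimethoxyphenoxy)phenoxy]ethenyl}stannane | COc1cc(OC)c(Oc2cc(OC)c(OC(=C)[Sn](CCCC)(CCCC)CCCC)c(OC)c2)c(OC)c1
F4 | step 7 | 2,3,4-trimethoxy-6-(ArAB-oxy)phenol | COc1cc(OC)c(Oc2cc(OC)c(Oc3cc(OC)c(OC)c(OC)c3O)c(OC)c2)c(OC)c1
F5 | step 7 | 2-(benzyloxy)-5-bromo-1,3-dimethoxybenzene | COc1cc(Br)cc(OC)c1OCc1ccccc1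
F6 | step 7 | benzyl ether of 17 (ArAD–OCH2Ph) | COc1cc(OC)c(Oc2cc(OC)c(Oc3cc(OC)c(OC)c(OC)c3Oc3cc(OC)c(OCc4ccccc4)c(OC)c3)c(OC)c2)c(OC)c1
F7 | step 21 | henicosaacetate of 40 | CC(=O)Oc1cc(OC(C)=O)c(Oc2cc(OC(C)=O)c(Oc3cc(OC(C)=O)c(OC(C)=O)c(OC(C)=O)c3Oc3cc(OC(C)=O)c(Oc4cc(OC(C)=O)c(OC(C)=O)c(OC(C)=O)c4Oc4cc(OC(C)=O)c(Oc5cc(OC(C)=O)c(OC(C)=O)c(OC(C)=O)c5Oc5cc(OC(C)=O)c(OC(C)=O)c(OC(C)=O)c5)c(OC(C)=O)c4)c(OC(C)=O)c3)c(OC(C)=O)c2)c(OC(C)=O)c1
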